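## Retrosynthetic overview

1. Target ⇒ its methyl ester; the last step is a selective saponification beside the tertiary C8 acetate.
2. Key cut C11–C12: mixed Kolbe electrolysis (anodic decarboxylative radical cross-coupling) of a C18 acetoxy acid with methyl hydrogen (S)-3-methylglutarate, which delivers C12–C16 with the C13 stereocentre ready-made.
3. The acetoxy acid ⇒ (−)-sclareol by one RuO4 cascade that leaves sclareol's own C13/C16 on O8 as the acetate; the C8–O bond is never broken.
4. Ring order: no carbocycle is built. Rings A and B (C5, C8, C9, C10) come intact from sclareol; a pyran ring C (sclareol oxide) forms only in passing and is cleaved in the same flask.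
5. Deliberately not used: carrying sclareol's C13–C15 chain forward (allylic transposition, oxidation, asymmetric hydrogenation).

Assumption: methyl hydrogen (S)-3-methylglutarate is bought as such (both antipodes of this half-ester are taken to be catalogue compounds); positions are given in labdane numbering.

## Route

Step 1
Reactants: 1 (−)-sclareol [(13R)-labd-14-ene-8α,13-diol]
Product: 5 8α-acetoxy-13,14,15,16-tetranorlabdan-12-oic acid, via hydroxy ketone 2 (not isolated), via sclareol oxide 3 (not isolated), via acetoxy aldehyde 4 (not isolated)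
Conditions: RuCl3·3H2O (2 mol %), NaIO4 (8 equiv), EtOAc/MeCN/H2O (2:2:3), 40 °C; NaHCO3 extraction, then acidify
Reagents that add atoms: sodium periodate, [Na+].[O-]I(=O)(=O)=O; water, O
Why: Catalytic ruthenium tetroxide oxidative cleavage cascade: the vinyl carbinol is degraded to methyl ketone 2, which closes on the 8α-hydroxyl and dehydrates to enol ether 3, and cleavage of its electron-rich C12=C13 bond leaves C13/C16 on O8 as the acetate while C12 is oxidised through aldehyde 4 to the acid; the C8–O bond is never broken, so 8R and C5, C9, C10 are carried over and no new stereocentre is made.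

Step 2
Reactants: 5 8α-acetoxy-13,14,15,16-tetranorlabdan-12-oic acid; 6 methyl hydrogen (S)-3-methylglutarate [(3S)-5-methoxy-3-methyl-5-oxopentanoic acid]
Product: 7 methyl (13S)-8α-acetoxylabdan-15-oate
Conditions: 5 (1 equiv), 6 (4 equiv), KOH (5 mol % of total acid), MeOH, Pt anode/Pt cathode, undivided cell, 200 mA/cm2, 40 °C, to pH 8
Reagents that add atoms: none
Why: Mixed Kolbe electrolysis (anodic decarboxylative radical–radical cross-coupling): both carboxylates lose CO2 at platinum to give unstabilised primary radicals (C11 of the decalin acid, C12 of the half-ester) that combine, the excess of 6 steering 5 statistically into the cross-product; the C13 centre lies β to the radical carbon and enters unchanged as S, C9 next to the C11 radical is not touched, and no new stereocentre is formed.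

Step 3
Reactants: 7 methyl (13S)-8α-acetoxylabdan-15-oate
Product: 9 (13S)-8α-acetoxylabdan-15-oic acid (target), via lithium carboxylate 8 (not isolated)
Conditions: LiOH·H2O (1.5 equiv), THF/H2O 3:1, 0 to 20 °C; then 1 M HCl to pH 3
Reagents that add atoms: lithium hydroxide, [Li+].[OH-]
Why: Chemoselective saponification (BAc2): hydroxide attacks the unhindered primary methyl ester roughly a hundred times faster than the acetate on the hindered tertiary C8, C13 is β to the carbonyl and cannot epimerise, and acidification of 8 releases the acid; no stereocentre is formed or touched.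

## Compound list

1 | (−)-sclareol, (13R)-labd-14-ene-8α,13-diol; (1R,2R,4aS,8aS)-1-[(3R)-3-hydroxy-3-methylpent-4-en-1-yl]-2,5,5,8a-tetramethyldecahydronaphthalen-2-ol | O[C@]1(C)CC[C@H]2C(C)(C)CCC[C@]2(C)[C@H]1CC[C@@](C)(O)C=C | starting material
2 | 8α-hydroxy-14,15-dinorlabdan-13-one; 4-[(1R,2R,4aS,8aS)-2-hydroxy-2,5,5,8a-tetramethyldecahydronaphthalen-1-yl]butan-2-one | O[C@]1(C)CC[C@H]2C(C)(C)CCC[C@]2(C)[C@H]1CCC(C)=O | intermediate
3 | sclareol oxide, 8α,13-epoxy-14,15-dinorlabd-12-ene (tricyclic enol ether, O bridging C8 and C13, C12=C13, trans-decalin) | O3[C@]1(C)CC[C@H]2C(C)(C)CCC[C@]2(C)[C@H]1CC=C3C | intermediate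
4 | 8α-acetoxy-13,14,15,16-tetranorlabdan-12-al; 2-[(1R,2R,4aS,8aS)-2-acetoxy-2,5,5,8a-tetramethyldecahydronaphthalen-1-yl]acetaldehyde | CC(=O)O[C@]1(C)CC[C@H]2C(C)(C)CCC[C@]2(C)[C@H]1CC=O | intermediate
5 | 8α-acetoxy-13,14,15,16-tetranorlabdan-12-oic acid; 2-[(1R,2R,4aS,8aS)-2-acetoxy-2,5,5,8a-tetramethyldecahydronaphthalen-1-yl]acetic acid | CC(=O)O[C@]1(C)CC[C@H]2C(C)(C)CCC[C@]2(C)[C@H]1CC(=O)O | intermediate
6 | methyl hydrogen (S)-3-methylglutarate; (3S)-5-methoxy-3-methyl-5-oxopentanoic acid | OC(=O)C[C@H](C)CC(=O)OC | starting material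
7 | methyl (13S)-8α-acetoxylabdan-15-oate; methyl (3S)-5-[(1R,2R,4aS,8aS)-2-acetoxy-2,5,5,8a-tetramethyldecahydronaphthalen-1-yl]-3-methylpentanoate | CC(=O)O[C@]1(C)CC[C@H]2C(C)(C)CCC[C@]2(C)[C@H]1CC[C@H](C)CC(=O)OC | intermediate
8 | lithium (13S)-8α-acetoxylabdan-15-oate | [Li+].CC(=O)O[C@]1(C)CC[C@H]2C(C)(C)CCC[C@]2(C)[C@H]1CC[C@H](C)CC(=O)[O-] | intermediate
9 | (13S)-8α-acetoxylabdan-15-oic acid; (3S)-5-[(1R,2R,4aS,8aS)-2-acetoxy-2,5,5,8a-tetramethyldecahydronaphthalen-1-yl]-3-methylpentanoic acid (CNP0470037.2) | CC(=O)O[C@]1(C)CC[C@H]2C(C)(C)CCC[C@]2(C)[C@H]1CC[C@H](C)CC(=O)O | target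

## Count and risks

Total step count: 3. Longest linear sequence: 3 steps (1 → 5 → 7 → 9).

Steps most likely to fail, in order of risk:

**Step 2 (mixed Kolbe coupling).** The risks are homodimers, disproportionation of the hindered C11 radical, and over-oxidation to a cation assisted by the C8 acetate. The fallback sets out from 5 and 6. Each acid is condensed with N-hydroxyphthalimide (N,N'-diisopropylcarbodiimide, DMAP cat., CH2Cl2, 20 °C) to give the N-(acyloxy)phthalimide of 5 F1 and the N-(acyloxy)phthalimide of 6 F2. The two redox-active esters are then joined by cathodic nickel catalysis (NiCl2·6H2O 20 mol %, 2,2':6',2''-terpyridine 20 mol %, AgNO3, NaI, NMP, Mg anode/reticulated vitreous carbon cathode, F2 in threefold excess, 20 °C). This is a reductive, metal-templated doubly decarboxylative C(sp3)–C(sp3) coupling in place of free-radical combination at an anode; the conditions are given from memory and would need checking. It comes back to the route at 7.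

**Step 1 (one-pot ruthenium cascade).** The risks are C–H hydroxylation at tertiary carbons and loss of the acetyl group to give sclareolide. The fallback sets out from 1. Osmium-catalysed cleavage (OsO4 1 mol %, NaIO4, THF/H2O, 45 °C) cannot oxidise aldehydes; it runs the same ketone/enol-ether relay through 2 and 3 but stops at acetoxy aldehyde 4, which is isolated by chromatography. A separate Pinnick oxidation (NaClO2, NaH2PO4, 2-methyl-2-butene, t-BuOH/H2O, 20 °C) then comes back to the route at 5. This way makes no compound that is not already numbered (F0).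

**Step 3 (selective saponification).** The risk is partial loss of the tertiary acetate. The fallback sets out from 7. Both esters are cleaved on purpose (KOH, MeOH/H2O, reflux) to (13S)-8α-hydroxylabdan-15-oic acid F3. The tertiary hydroxyl is then re-acetylated (Ac2O, DMAP, Et3N, CH2Cl2, 40 °C), and the mixed anhydride at C15 is hydrolysed during an aqueous pyridine work-up. It comes back to the route at 9.

## Further compounds

F0 | step 1 | none | none
F1 | step 2 | N-(acyloxy)phthalimide of 5; 1,3-dioxoisoindolin-2-yl 2-[(1R,2R,4aS,8aS)-2-acetoxy-2,5,5,8a-tetramethyldecahydronaphthalen-1-yl]acetate | CC(=O)O[C@]1(C)CC[C@H]2C(C)(C)CCC[C@]2(C)[C@H]1CC(=O)ON3C(=O)c4ccccc4C3=O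
F2 | step 2 | N-(acyloxy)phthalimide of 6; 1-(1,3-dioxoisoindolin-2-yl) 5-methyl (3R)-3-methylpentanedioate (same spatial arrangement as 6, descriptor changed by priority) | O=C(C[C@H](C)CC(=O)OC)ON1C(=O)c2ccccc2C1=O
F3 | step 3 | (13S)-8α-hydroxylabdan-15-oic acid; (3S)-5-[(1R,2R,4aS,8aS)-2-hydroxy-2,5,5,8a-tetramethyldecahydronaphthalen-1-yl]-3-methylpentanoic acid | O[C@]1(C)CC[C@H]2C(C)(C)CCC[C@]2(C)[C@H]1CC[C@H](C)CC(=O)O
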